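All runs are simulated for substances that don't exist; scatter was added.

In cedar, with a small charge of catalyst (54 mM), target leads the isomer of the product by 33% to 15% at 10.0 h. In alder, with 120 mM, they stand at 14% and 16% at 4.00 h. Starting material goes to target by itself and to the isomer with the catalyst's help, so the bench rule says that the early ratio of target to isomer, the selectivity, falls in step with the catalyst.

| flask | starting material | catalyst | remark | time |
|---|---|---|---|---|
| cedar | 0.80 M | 54 mM | run made earlier |  |
| alder | 0.80 M | 120 mM | run made earlier |  |
| elm | 1.2 M | 80 mM | run made earlier |  |
| flask | 0.80 M | 80 mM |  | 50 h |

- cedar (time / h: target / %, isomer of the product / %, starting material / %): 10.0: 33, 15, 52; 20.0: 42, 31, 30; 30.0: 47, 33, 22; 40.0: 49, 36, 11; 48.0: 50, 36, 10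
- alder (time / h: target / %, isomer of the product / %, starting material / %): 4.00: 14, 16, 68; 8.00: 22, 28, 45; 15.0: 30, 44, 26; 25.0: 38, 54, 13; 48.0: 26, 65, 11
- elm (time / h: target / %, isomer of the product / %, starting material / %): 10.0: 27, 26, 45; 20.0: 38, 38, 23; 30.0: 47, 44, 11; 40.0: 43, 45, 12; 48.0: 44, 48, 10

(each reading ± 2 percentage points)

- ratio of target to isomer of the product at 8.0 min
- ratio of target to isomer of the product at 50 h

- amounts and yields of target count crystals too
- given per volume of solution although it is solid: crystals
- steps under discussion: starting material <-> target; starting material + catalyst <-> isomer of the product + catalyst; crystals <-> target; starting material -> decomposition product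

Multiply each early ratio by its catalyst charge: cedar reads 119 mM and alder 105 mM. Their mean, 112 mM, is my reading of the balance catalyst, the charge at which target and isomer are made equally fast. Elm, with 1.2 M of starting material, reads 83.1 mM, and I leave it out of the mean, since the flask has 0.80 M of starting material, as cedar and alder do. Since 8.0 min is far shorter than alder's first reading, I expect a ratio of 1.40 in the flask, the balance catalyst over its 80 mM.

The rule counts only what is made, and alder shows its border. At 48.0 h alder's ratio is 0.400 where the rule says 0.933, a quotient of 0.429, and its target has fallen from 38% to 26%. For the late question I therefore commit only to a bracket: the flask's catalyst lies between cedar's and alder's, so its ratio should lie between their last readings, 0.400 and 1.39.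

The forecast gives 1.1 at 8.0 min and 0.8 at 50 h, holding that “Eight minutes is far too short for any reversal”, and its early number is below mine.

The flask gives 1.33 at 8.0 min and 0.768 at 50 h, against my 1.40 and my bracket. For the neighbour flask with 0.048 M of catalyst, the balance catalyst gives 2.33 at 8.0 min, and that neighbour shows 2.21.

    starting material ⇌ target (K = 0.0840, k = 0.0520 /h)
    starting material + catalyst ⇌ isomer of the product + catalyst, rate k2*[starting material]*[catalyst] forward; the back reaction follows from the equilibrium constant (K = 24.0, k = 0.470 /M/h)
    crystals ⇌ target, rate k3*(cs3 - [target]) while solid is left; crystals form when [target] > cs3 (solubility = 8.40 mM, k = 7.60 /h)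
    starting material → decomposition product (k = 6.40 × 10⁻⁵ /h)

In the flask, dissolved target has a half-life of 1.1 h for going back through starting material, short against 50 h, and at 50.0 h it is made 0.996 times as fast as it is used, each step taken net and going into crystals counted as use. At that time crystals stand at 38.4% of the charge and target in all its forms at 39.4%, and at 500 h the flask holds 95.4% isomer of the product and 0.333% target.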